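The route rests on disconnecting ring carbon C1 of the benzene ring from C2′, the internal carbon of the 1,1-disubstituted alkene. Both atoms have an oxygen-bearing neighbour: ring C2 carries the phenol O and C3′ carries the ester O. Each oxygen is made to steer its neighbour. The phenol, masked as a MOM ether, directs lithiation to C1. The free (S)-propargylic alcohol, as its magnesium alkoxide, directs a copper-catalysed anti-carbomagnesiation that puts the aryl group on the internal alkyne carbon. One operation joins both halves, fixes the branched regiochemistry and, on protonolysis, creates the exo-methylene group while the stereocentre stays untouched. The precursor is a terminal 1,5-enyn-3-ol, not an alkene.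

Key step: step 6

Remark: C3′ is read as S and the ester as the (Z)-2-methylbut-2-enoate (angelate). Side-chain atoms run from C1′ (=CH2) to C7′, and ring atoms run from C1 (side chain) and C2 (OH) to C6 (H).

Step 1
Reactants: 1 2,4-dimethoxy-3-methylbenzaldehyde
Product: 3 2,4-dimethoxy-3-methylphenol, via aryl formate 2 (not isolated)
Conditions: mCPBA, CH2Cl2, 0 °C → rt; then K2CO3 (cat.), MeOH, rt
Reagents that add atoms: mCPBA (3-chloroperoxybenzoic acid), O=C(OO)c1cccc(Cl)c1
Why: Baeyer–Villiger oxidation (Dakin-type outcome): in the peracid adduct the electron-rich 2,4-dialkoxyaryl group migrates to oxygen in preference to hydride, and carbonate-catalysed methanolysis of formate 2 then frees the phenol; no stereocentre is involved.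

Step 2
Reactants: 3 2,4-dimethoxy-3-methylphenol
Product: 4 1,3-dimethoxy-4-(methoxymethoxy)-2-methylbenzene
Conditions: MOMCl, i-Pr2NEt, CH2Cl2, 0 °C → rt
Reagents that add atoms: chloromethyl methyl ether (MOMCl), COCCl
Why: O-alkylation of the phenol with a reactive α-chloro ether (acetal protection) should be fast even next to the ortho-methoxy group, and it gives a group that resists organolithium and Grignard reagents and directs ortho-metalation more strongly than OMe.

Step 3
Reactants: 5 4-methylpent-3-enoic acid
Product: 7 N-methoxy-N,4-dimethylpent-3-enamide, via acyl imidazolide 6 (not isolated)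
Conditions: CDI, CH2Cl2, rt; then MeNHOMe·HCl, rt
Reagents that add atoms: N,O-dimethylhydroxylamine hydrochloride, CNOC.Cl
Why: Weinreb amide formation through acyl imidazolide 6 runs without strong acid or base, so the β,γ-double bond should stay out of conjugation.

Step 4
Reactants: 7 N-methoxy-N,4-dimethylpent-3-enamide
Product: 9 6-methyl-1-(trimethylsilyl)hept-5-en-1-yn-3-one, via lithium hemiaminal adduct 8 (not isolated)
Conditions: trimethylsilylacetylene, n-BuLi, THF, −78 °C; add 7, −78 → 0 °C; cold sat. aq. NH4Cl
Reagents that add atoms: trimethylsilylacetylene, C#C[Si](C)(C)C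
Why: Weinreb ketone synthesis: the lithium acetylide adds only once because the chelated adduct 8 survives until the cold, buffered quench, which also limits enolisation of the doubly activated CH2 group of 9.

Step 5
Reactants: 9 6-methyl-1-(trimethylsilyl)hept-5-en-1-yn-3-one
Product: 11 (S)-6-methylhept-5-en-1-yn-3-ol, via silylated alkynol 10 (not isolated)
Conditions: Ru[(S,S)-TsDPEN](p-cymene) (preformed 16-electron complex, 1 mol %), i-PrOH, rt; evaporate; then K2CO3 (cat.), MeOH, 0 °C → rt
Reagents that add atoms: none
Why: Noyori asymmetric transfer hydrogenation of an α,β-acetylenic ketone: the (S,S)-Ru hydride/amine catalyst places the alkynyl flank where an aryl group would sit and should deliver hydride to the face that gives the S carbinol centre, the base-free medium leaves the β,γ-alkene in place, and carbonate-catalysed methanolysis then removes the C(sp)–SiMe3 group of 10.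

Step 6
Reactants: 4 1,3-dimethoxy-4-(methoxymethoxy)-2-methylbenzene; 11 (S)-6-methylhept-5-en-1-yn-3-ol
Product: 16 (S)-2-[3,5-dimethoxy-2-(methoxymethoxy)-4-methylphenyl]-6-methylhepta-1,5-dien-3-ol, via aryllithium 12 (not isolated), via aryl Grignard reagent 13 (not isolated), via magnesium alkoxide 14 (not isolated), via oxamagnesacycle 15 (not isolated)
Conditions: 4 (2 equiv), n-BuLi, THF, 0 °C; MgBr2·OEt2, 0 °C → rt; CuI (20 mol %), toluene; add 14 (from 11, EtMgBr 1.0 equiv, THF, 0 °C); rt → 40 °C; sat. aq. NH4Cl
Reagents that add atoms: none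
Why: n-BuLi is held by the acetal oxygens of 4 and removes the adjacent ring hydrogen (directed ortho-metalation), and MgBr2 converts aryllithium 12 into Grignard reagent 13. With Cu(I), 13 forms an arylcopper species that is bound by magnesium alkoxide 14 and adds across the terminal alkyne in anti fashion, aryl to the internal carbon C2′ and metal to C1′, to give oxamagnesacycle 15, whose C–Mg and O–Mg bonds are protonated on quench to leave the exo-methylene group and the free alcohol of 16. The closest known reaction type is the copper-catalysed anti-carbomagnesiation of terminal propargylic alcohols, which is established for aryl Grignard reagents and for enantioenriched secondary carbinols. No ring remains in the product; the only ring closed is the transient five-membered 2,5-dihydro-1,2-oxamagnesole 15, closed by binding of the vinylic magnesium to the alkoxide oxygen and opened again on quench. No stereocentre is created, and the S centre at C3′ is carried through because neither its C–O nor its C–H bond is broken. The step needs branched regioselectivity, secured by the alkoxide next to the alkyne, site-selective metalation at the ring carbon next to OMOM instead of the one next to OMe, secured by the stronger chelating acetal, and chemoselectivity over the C5′=C6′ alkene, which is inert to arylcopper and Grignard reagents.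

Step 7
Reactants: 16 (S)-2-[3,5-dimethoxy-2-(methoxymethoxy)-4-methylphenyl]-6-methylhepta-1,5-dien-3-ol; 17 angelic acid, (Z)-2-methylbut-2-enoic acid
Product: 19 (S)-2-[3,5-dimethoxy-2-(methoxymethoxy)-4-methylphenyl]-6-methylhepta-1,5-dien-3-yl (Z)-2-methylbut-2-enoate, via mixed anhydride 18 (not isolated)
Conditions: 17, 2,4,6-Cl3C6H2COCl, Et3N, toluene, rt; then 16, 80 °C (no DMAP)
Reagents that add atoms: none
Why: Yamaguchi-type mixed-anhydride esterification without DMAP: alcohol 16 attacks the less hindered angeloyl carbonyl of 18, the lack of a nucleophilic catalyst closes the addition–elimination path from angelate to tiglate, and the S centre is retained because its C–O bond is not broken.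

Step 8
Reactants: 19 (S)-2-[3,5-dimethoxy-2-(methoxymethoxy)-4-methylphenyl]-6-methylhepta-1,5-dien-3-yl (Z)-2-methylbut-2-enoate
Product: 21 (S)-2-(2-hydroxy-3,5-dimethoxy-4-methylphenyl)-6-methylhepta-1,5-dien-3-yl (Z)-2-methylbut-2-enoate, via aryl silyl ether 20 (not isolated)
Conditions: TMSOTf, 2,2′-bipyridyl, MeCN, 0 °C → rt; then H2O
Reagents that add atoms: none
Why: Lewis-acid acetal cleavage buffered by a pyridine-type base: TMSOTf/2,2′-bipyridyl converts the aryl MOM ether into aryl silyl ether 20 without free acid and water then hydrolyses the O–Si bond, so the allylic angelate, both trisubstituted alkenes and the electron-rich 1,1-disubstituted alkene should survive.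

Compound list
1 | 2,4-dimethoxy-3-methylbenzaldehyde | COc1ccc(C=O)c(OC)c1C | starting material
2 | 2,4-dimethoxy-3-methylphenyl formate | COc1ccc(OC=O)c(OC)c1C | intermediate
3 | 2,4-dimethoxy-3-methylphenol | COc1ccc(O)c(OC)c1C | intermediate
4 | 1,3-dimethoxy-4-(methoxymethoxy)-2-methylbenzene | COCOc1ccc(OC)c(C)c1OC | intermediate
5 | 4-methylpent-3-enoic acid | CC(C)=CCC(=O)O | starting material
6 | 1-(imidazol-1-yl)-4-methylpent-3-en-1-one | CC(C)=CCC(=O)n1ccnc1 | intermediate
7 | N-methoxy-N,4-dimethylpent-3-enamide | CC(C)=CCC(=O)N(C)OC | intermediate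
8 | lithium 3-[methoxy(methyl)amino]-6-methyl-1-(trimethylsilyl)hept-5-en-1-yn-3-olate | CC(C)=CCC(O[Li])(C#C[Si](C)(C)C)N(C)OC | intermediate
9 | 6-methyl-1-(trimethylsilyl)hept-5-en-1-yn-3-one | CC(C)=CCC(=O)C#C[Si](C)(C)C | intermediate
10 | (S)-6-methyl-1-(trimethylsilyl)hept-5-en-1-yn-3-ol | C[Si](C)(C)C#C[C@H](CC=C(C)C)O | intermediate
11 | (S)-6-methylhept-5-en-1-yn-3-ol | C#C[C@H](CC=C(C)C)O | intermediate
12 | [3,5-dimethoxy-2-(methoxymethoxy)-4-methylphenyl]lithium | [Li]c1cc(OC)c(C)c(OC)c1OCOC | intermediate
13 | [3,5-dimethoxy-2-(methoxymethoxy)-4-methylphenyl]magnesium bromide | Br[Mg]c1cc(OC)c(C)c(OC)c1OCOC | intermediate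
14 | bromomagnesium (S)-6-methylhept-5-en-1-yn-3-olate | C#C[C@H](CC=C(C)C)O[Mg]Br | intermediate
15 | (S)-4-[3,5-dimethoxy-2-(methoxymethoxy)-4-methylphenyl]-5-(3-methylbut-2-enyl)-2,5-dihydro-1,2-oxamagnesole | [Mg]1C=C(c2cc(OC)c(C)c(OC)c2OCOC)[C@H](CC=C(C)C)O1 | intermediate
16 | (S)-2-[3,5-dimethoxy-2-(methoxymethoxy)-4-methylphenyl]-6-methylhepta-1,5-dien-3-ol | C=C(c1cc(OC)c(C)c(OC)c1OCOC)[C@H](CC=C(C)C)O | intermediate
17 | angelic acid, (Z)-2-methylbut-2-enoic acid | OC(=O)/C(C)=C\C | starting material
18 | (Z)-2-methylbut-2-enoic 2,4,6-trichlorobenzoic anhydride | O=C(OC(=O)/C(C)=C\C)c1c(Cl)cc(Cl)cc1Cl | intermediate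
19 | (S)-2-[3,5-dimethoxy-2-(methoxymethoxy)-4-methylphenyl]-6-methylhepta-1,5-dien-3-yl (Z)-2-methylbut-2-enoate | C=C(c1cc(OC)c(C)c(OC)c1OCOC)[C@H](CC=C(C)C)OC(=O)/C(C)=C\C | intermediate
20 | (S)-2-[3,5-dimethoxy-4-methyl-2-(trimethylsilyloxy)phenyl]-6-methylhepta-1,5-dien-3-yl (Z)-2-methylbut-2-enoate | C=C(c1cc(OC)c(C)c(OC)c1O[Si](C)(C)C)[C@H](CC=C(C)C)OC(=O)/C(C)=C\C | intermediate
21 | (S)-2-(2-hydroxy-3,5-dimethoxy-4-methylphenyl)-6-methylhepta-1,5-dien-3-yl (Z)-2-methylbut-2-enoate | C=C(c1cc(OC)c(C)c(OC)c1O)[C@H](CC=C(C)C)OC(=O)/C(C)=C\C | target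

Total step count: 8.
Longest linear sequence: 6 steps (5 → 7 → 9 → 11 → 16 → 19 → 21).

Steps most likely to fail

Step 6 (key step). Transfer of the hindered, chelated ortho-alkoxyaryl group from copper to the alkyne may be slow. Metalation of the terminal alkyne C–H and simple protonation of the aryl reagent could then take over. The fallback runs from 11 and 12 back to 16 and moves the bond formation to palladium.
- Alkynol 11 undergoes NHC–copper-catalysed α-selective protoboration (B2pin2, MeOH) to give (S)-6-methyl-2-(4,4,5,5-tetramethyl-1,3,2-dioxaborolan-2-yl)hepta-1,5-dien-3-ol F1.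
- Aryllithium 12 is quenched with iodine to give 1-iodo-3,5-dimethoxy-2-(methoxymethoxy)-4-methylbenzene F2.
- Suzuki–Miyaura coupling of the two (Pd(dppf)Cl2, K3PO4, THF–H2O) forms the same ring C1–C2′ bond and returns to 16.

Step 7. The activated angeloyl unit may isomerise from Z to E, or acylation of the hindered secondary alcohol may stall at a temperature that still preserves the Z geometry. The fallback runs from 16 back to 19 and builds the Z-alkene on the substrate instead of carrying it in.
- Alcohol 16 is esterified (EDC, DMAP, CH2Cl2) with 2-[bis(2,2,2-trifluoroethoxy)phosphoryl]propanoic acid to give the corresponding (S)-dienyl 2-[bis(2,2,2-trifluoroethoxy)phosphoryl]propanoate F3.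
- Still–Gennari olefination with acetaldehyde (KHMDS, 18-crown-6, THF, −78 °C) sets the (Z)-2-methylbut-2-enoate and returns to 19.

Step 8. The allylic ester may ionise or migrate, or the electron-rich styrene-type alkene may be attacked while the acetal is activated. The fallback runs from 16 to 21 and changes the order of events, so that no acetal has to be cleaved in the presence of the ester.
- The MOM group is removed at the alcohol stage (TMSOTf, 2,2′-bipyridyl, then water) to give (S)-2-(2-hydroxy-3,5-dimethoxy-4-methylphenyl)-6-methylhepta-1,5-dien-3-ol F4.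
- Both hydroxyl groups are acylated with excess 18 to give the bis-angelate, 2-[(S)-3-{[(Z)-2-methylbut-2-enoyl]oxy}-6-methylhepta-1,5-dien-2-yl]-4,6-dimethoxy-5-methylphenyl (Z)-2-methylbut-2-enoate F5.
- The much more electrophilic aryl ester is cleaved chemoselectively by aminolysis with pyrrolidine (THF, 0 °C), which gives 21.

Further compounds
F1 | step 6 | (S)-6-methyl-2-(4,4,5,5-tetramethyl-1,3,2-dioxaborolan-2-yl)hepta-1,5-dien-3-ol | C=C(B1OC(C)(C)C(C)(C)O1)[C@H](CC=C(C)C)O
F2 | step 6 | 1-iodo-3,5-dimethoxy-2-(methoxymethoxy)-4-methylbenzene | COCOc1c(I)cc(OC)c(C)c1OC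
F3 | step 7 | (S)-2-[3,5-dimethoxy-2-(methoxymethoxy)-4-methylphenyl]-6-methylhepta-1,5-dien-3-yl 2-[bis(2,2,2-trifluoroethoxy)phosphoryl]propanoate | C=C(c1cc(OC)c(C)c(OC)c1OCOC)[C@H](CC=C(C)C)OC(=O)C(C)P(=O)(OCC(F)(F)F)OCC(F)(F)F
F4 | step 8 | (S)-2-(2-hydroxy-3,5-dimethoxy-4-methylphenyl)-6-methylhepta-1,5-dien-3-ol | C=C(c1cc(OC)c(C)c(OC)c1O)[C@H](CC=C(C)C)O
F5 | step 8 | 2-[(S)-3-{[(Z)-2-methylbut-2-enoyl]oxy}-6-methylhepta-1,5-dien-2-yl]-4,6-dimethoxy-5-methylphenyl (Z)-2-methylbut-2-enoate | C=C(c1cc(OC)c(C)c(OC)c1OC(=O)/C(C)=C\C)[C@H](CC=C(C)C)OC(=O)/C(C)=C\C
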